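The numbers in the tables come from a simulation with made-up constants; scatter was added.

Something stays put here: in Monday's run, product and substrate still add up to 99.1% of the charge at 40.0 min, so I read both answers side by side from that run. You asked for a quick number and guessed that your flask is Monday's run on a slower clock. I think you are right.

| flask | substrate | reagent | free catalyst | remark | time |
|---|---|---|---|---|---|
| Sunday's | 0.25 M | 0.50 M | 1.4 mM | run made earlier |  |
| Wednesday's | 1 M | 0.50 M | 1.4 mM | run made earlier |  |
| Monday's | 0.50 M | 0.50 M | 2.1 mM | run made earlier |  |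
| flask | 0.50 M | 0.500 M | 1.4 mM |  | 80 min |

| run | time / min | product / % | substrate / % |
|---|---|---|---|
| Sunday's | 5.00 | 8.1 | 91.3 |
| Sunday's | 15.0 | 24.0 | 75.8 |
| Sunday's | 30.0 | 45.4 | 54.7 |
| Sunday's | 40.0 | 57.6 | 42.1 |
| Sunday's | 60.0 | 78.6 | 22.4 |
| Sunday's | 80.0 | 91.0 | 8.5 |
| Wednesday's | 12.0 | 5.7 | 94.1 |
| Wednesday's | 25.0 | 12.0 | 88.6 |
| Wednesday's | 40.0 | 17.1 | 82.4 |
| Wednesday's | 50.0 | 21.2 | 78.8 |
| Wednesday's | 60.0 | 24.3 | 75.5 |
| Wednesday's | 80.0 | 30.5 | 68.6 |
| Monday's | 8.00 | 10.5 | 89.5 |
| Monday's | 20.0 | 25.1 | 74.3 |
| Monday's | 40.0 | 45.9 | 53.2 |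
| Monday's | 60.0 | 63.7 | 36.5 |
| Monday's | 80.0 | 75.5 | 24.1 |

(each reading ± 0.3 percentage points)

- what was read earlier has a scatter of 0.3 percentage points, one standard deviation

- concentration of product at 80 min, in M
- concentration of substrate at 80 min, in M

Your flask has Monday's substrate and reagent charges but less free catalyst, 1.4 mM against 2.1 mM. So the open question is whether rate follows c(free catalyst). Early product per catalyst per minute reads 2.89 min⁻¹ on Sunday, 3.12 min⁻¹ on Monday and 3.39 min⁻¹ on Wednesday. Monday's reading is higher than Sunday's and lower than Wednesday's, and its substrate charge lies between theirs too. I therefore take rate as proportional to c(free catalyst), and then, with substrate and reagent charges held, a flask's time converts to Monday's clock: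

time × c(free catalyst) in the flask ÷ c(free catalyst) on Monday = 80 min × 1.4 mM ÷ 2.1 mM = 53.3 min

I call this the flask's Monday-minutes, a normalised time, and it is shorter than the flask's own time. It falls between Monday's readings at 40.0 min and 60.0 min, and a straight line between them gives:

product 57.8% of 0.50 M = 0.289 M

substrate 42.1% of 0.50 M = 0.211 M

The forecast stands at 0.289 M product and 0.211 M substrate, with the words “rate looks first order in catalyst”.

The flask gives 0.292 M product and 0.208 M substrate. Product moves by a tenth of itself at 69.6 min with the charges held, or at 1.22 mM of free catalyst with the time held. In Monday-minutes these are 46.4 min and 46.5 min, nearly one point on Monday's curve.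

    reagent + free catalyst ⇌ catalyst intermediate A (K = 1.50 M⁻¹, k = 1300 M⁻¹ h⁻¹)
    substrate + catalyst intermediate A → catalyst intermediate B (k = 11000 M⁻¹ h⁻¹)
    catalyst intermediate B → by-product + catalyst intermediate C (k = 360 h⁻¹)
    catalyst intermediate C → catalyst intermediate D (k = 20000 h⁻¹)
    catalyst intermediate D → free catalyst + product (k = 2500 h⁻¹)
    catalyst intermediate C → spent catalyst (k = 0.0470 h⁻¹)

For a neighbour like this flask, with 8.4 × 10⁻⁴ M of free catalyst, 80 min comes to 32.0 min in Monday-minutes. Between Monday's readings at 20.0 min and 40.0 min, that gives 37.6% product and 61.6% substrate. The computed neighbour holds 38.6% product and 61.3% substrate.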